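**Retrosynthetic overview**
- The target (R)-4-aryl-5,8-dihydroxytetralone is traced back to a seven-membered aryl lactone, (5R)-5-aryl-4,5-dihydro-1-benzoxepin-2(3H)-one. The lactone acyl group is shifted onto the ring carbon ortho to OMe (Fries-type) and the resulting peri-OMe is cleaved by chelation.
- Key disconnection: the bond between the diarylmethine carbon and its CH2 neighbour. It is made from a carbene-bound homoenolate of acrolein (nucleophilic β-carbon) and the exocyclic carbon of a naphthoquinone methide. This 1,6-addition/lactonisation sets the only stereocenter.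
- The quinone methide is released in the flask from a diaryl(tosyl)methane, itself made from the aryllithium of 4-bromo-5-methoxy-1-naphthol and 2-hydroxy-5-methoxybenzaldehyde.
- Ring order: both aromatic systems are bought; the seven-membered lactone forms in the key step; the six-membered ketone ring forms last by ring contraction.

Assumption: 5-methoxynaphthalen-1-ol is taken as a catalogue starting material, and the sense of induction of the carbene step is assigned empirically (both enantiomers of the precatalyst are commercial; the one that furnishes the (5R) lactone in a pilot run is used).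

**Step 1**
Reactants: 1 5-methoxynaphthalen-1-ol
Product: 2 4-bromo-5-methoxynaphthalen-1-ol
Conditions: N-bromosuccinimide (1.0 equiv), MeCN, −20 → 0 °C, dark
Reagents that add atoms: N-bromosuccinimide, O=C1CCC(=O)N1Br
Why: Electrophilic aromatic bromination of a 1-naphthol in MeCN goes to the α-position para to OH, and a peri-OMe does not block that position (1,5-dimethoxynaphthalene also brominates at C4); any 2-bromo isomer is removed by chromatography.

**Step 2**
Reactants: 2 4-bromo-5-methoxynaphthalen-1-ol; 3 2-hydroxy-5-methoxybenzaldehyde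
Product: 7 4-[(2-hydroxy-5-methoxyphenyl)(4-methylbenzenesulfonyl)methyl]-5-methoxynaphthalen-1-ol (racemic), via sodium 2-formyl-4-methoxyphenolate 4 (not isolated), via sodium 4-lithio-5-methoxynaphthalen-1-olate 5 (not isolated), via benzhydrol triol 6 (not isolated)
Conditions: 2, NaH (1.05 equiv), THF, 0 °C, then t-BuLi (2.1 equiv), −78 °C; add 3 pre-treated with NaH (1.05 equiv) in THF, −78 → 0 °C; then TolSO2Na (3 equiv), AcOH–H2O, 25 °C
Reagents that add atoms: sodium 4-methylbenzenesulfinate, [Na+].[O-]S(=O)c1ccc(C)cc1
Why: Bromine–lithium exchange on the naphtholate gives an aryllithium held by the peri-OMe, which adds 1,2 to the aldehyde phenolate; the doubly hydroxy-activated benzhydrol then ionises in AcOH and is trapped at sulfur by sulfinate (SN1-type substitution) to give a bench-stable quinone methide precursor, whose racemic stereocenter is erased in step 3.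

**Step 3**
Reactants: 7 4-[(2-hydroxy-5-methoxyphenyl)(4-methylbenzenesulfonyl)methyl]-5-methoxynaphthalen-1-ol; 8 acrolein (prop-2-enal)
Product: 10 (5R)-5-(4-hydroxy-8-methoxynaphthalen-1-yl)-7-methoxy-4,5-dihydro-1-benzoxepin-2(3H)-one, via naphthoquinone methide 9 (not isolated)
Conditions: cis-2-mesityl-5a,10b-dihydro-4H,6H-indeno[2,1-b][1,2,4]triazolo[4,3-d][1,4]oxazin-2-ium chloride (15 mol %, using the enantiomer that gives the (5R) product), K2CO3 (1.3 equiv), 4 Å MS, THF (0.05 M), 0 → 25 °C, acrolein (3 equiv) by syringe pump over 6 h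
Reagents that add atoms: none
Why: Proposed new method: K2CO3 eliminates sulfinate from 7 to give quinone methide 9, while the triazolylidene adds to acrolein to form the Breslow intermediate, whose β-carbon (homoenolate) attacks the exocyclic carbon of 9 in a 1,6-addition driven by re-aromatisation to the naphtholate; tautomerisation gives an acyl azolium that the ortho phenolate captures to close the seven-membered lactone and release the carbene, and the chiral carbene-bound homoenolate discriminates the two faces of the single-geometry quinone methide (hydrogen bond from its ortho OH to the enol) to set C5 as (R); the closest known reaction type is the carbene-catalysed formal [4+3] annulation of enals with ortho-quinone methides and ortho-hydroxyphenyl para-quinone methides released from sulfones, and new here are the β-unsubstituted enal and the unshielded naphthoquinone methide.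

**Step 4**
Reactants: 10 (5R)-5-(4-hydroxy-8-methoxynaphthalen-1-yl)-7-methoxy-4,5-dihydro-1-benzoxepin-2(3H)-one
Product: 12 (4R)-5,8-dihydroxy-4-(4-hydroxy-8-methoxynaphthalen-1-yl)-3,4-dihydronaphthalen-1(2H)-one, via methyl ether 11 (not isolated)
Conditions: AlCl3 (5 equiv), CH2Cl2–MeNO2 (4:1), 0 → 25 °C; then 1 M HCl, 0 °C
Reagents that add atoms: none
Why: AlCl3 ionises the aryl lactone to a tethered acylium that acylates the carbon ortho to OMe (intramolecular Friedel–Crafts acylation, a Fries-type acyl shift as in dihydrocoumarin to 4-hydroxyindan-1-one), and the peri-methoxy ketone so formed is demethylated through its six-membered aluminium chelate while the non-chelated naphthyl OMe stays; no bond to the stereocenter is touched, so (R) is carried through.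

**Compound list**
1 | 5-methoxynaphthalen-1-ol | COc1cccc2c(O)cccc12 | starting material
2 | 4-bromo-5-methoxynaphthalen-1-ol | COc1cccc2c(O)ccc(Br)c12 | intermediate
3 | 2-hydroxy-5-methoxybenzaldehyde | COc1ccc(O)c(C=O)c1 | starting material
4 | sodium 2-formyl-4-methoxyphenolate | [Na+].[O-]c1ccc(OC)cc1C=O | intermediate
5 | sodium 4-lithio-5-methoxynaphthalen-1-olate | [Na+].[O-]c1ccc([Li])c2c(OC)cccc12 | intermediate
6 | 4-[hydroxy(2-hydroxy-5-methoxyphenyl)methyl]-5-methoxynaphthalen-1-ol (racemic) | COc1ccc(O)c(C(O)c2ccc(O)c3cccc(OC)c23)c1 | intermediate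
7 | 4-[(2-hydroxy-5-methoxyphenyl)(4-methylbenzenesulfonyl)methyl]-5-methoxynaphthalen-1-ol (racemic) | COc1ccc(O)c(C(c2ccc(O)c3cccc(OC)c23)S(=O)(=O)c2ccc(C)cc2)c1 | intermediate
8 | acrolein (prop-2-enal) | C=CC=O | starting material
9 | 4-[(2-hydroxy-5-methoxyphenyl)methylidene]-5-methoxynaphthalen-1(4H)-one | COc1ccc(O)c(C=C2C=CC(=O)c3cccc(OC)c32)c1 | intermediate
10 | (5R)-5-(4-hydroxy-8-methoxynaphthalen-1-yl)-7-methoxy-4,5-dihydro-1-benzoxepin-2(3H)-one | COc1cccc2c(O)ccc([C@H]3CCC(=O)Oc4ccc(OC)cc43)c12 | intermediate
11 | (4R)-5-hydroxy-4-(4-hydroxy-8-methoxynaphthalen-1-yl)-8-methoxy-3,4-dihydronaphthalen-1(2H)-one | COc1cccc2c(O)ccc([C@H]3CCC(=O)c4c(OC)ccc(O)c43)c12 | intermediate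
12 | (4R)-5,8-dihydroxy-4-(4-hydroxy-8-methoxynaphthalen-1-yl)-3,4-dihydronaphthalen-1(2H)-one | COc1cccc2c(O)ccc([C@H]3CCC(=O)c4c(O)ccc(O)c43)c12 | target

**Totals**
Total step count: 4. Longest linear sequence: 4 steps (1 → 2 → 7 → 10 → 12).

**Three steps most likely to fail, with fallbacks**

Step 3 is the most exposed. Acrolein can polymerise or undergo oxa-Michael addition with the phenolates, and face selectivity on an unshielded quinone methide is untested. The fallback sets out from 7 and comes back at 10. The carbene homoenolate is replaced by the zinc homoenolate Zn(CH2CH2CO2Et)2, made from 1-ethoxy-1-(trimethylsilyloxy)cyclopropane and ZnCl2 in Et2O. Using 3.5 equiv with Cu(OTf)2 (5 mol %) and N,N-bis(1-phenylethyl)dinaphtho[2,1-d:1',2'-f][1,3,2]dioxaphosphepin-4-amine (10 mol %; axis and both stereocenters of like configuration, in whichever enantiomeric series gives the (4R) ester) in toluene–THF at −30 °C, the first equivalents deprotonate the phenols and release 9, and the remainder adds 1,6 under copper catalysis. This gives ethyl (4R)-4-(2-hydroxy-5-methoxyphenyl)-4-(4-hydroxy-8-methoxynaphthalen-1-yl)butanoate F1. Warming F1 with catalytic TsOH in toluene at 80 °C closes the lactone with loss of ethanol and rejoins the route at 10.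

Step 4 is next. The free, electron-rich naphthol may be protonated at its ipso carbon under AlCl3, which could erode ee by retro-Friedel–Crafts cleavage; the acylium could also close onto naphthalene C2; and the naphthyl OMe could be lost. The fallback sets out from 10 and comes back at 12. K2CO3, BnBr and MeOH in DMF open the lactone and benzylate both phenols, giving methyl (4R)-4-[2-(benzyloxy)-5-methoxyphenyl]-4-[4-(benzyloxy)-8-methoxynaphthalen-1-yl]butanoate F2. LiOH in THF–H2O gives (4R)-4-[2-(benzyloxy)-5-methoxyphenyl]-4-[4-(benzyloxy)-8-methoxynaphthalen-1-yl]butanoic acid F3. Its acid chloride ((COCl)2, catalytic DMF) is cyclised with SnCl4 in CH2Cl2 at −78 °C to (4R)-5-(benzyloxy)-4-[4-(benzyloxy)-8-methoxynaphthalen-1-yl]-8-methoxy-3,4-dihydronaphthalen-1(2H)-one F4. BCl3 with pentamethylbenzene in CH2Cl2 (−78 → 0 °C) then removes both benzyl groups and the chelated peri-OMe to give 12.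

Step 2 is third. Exchange on a naphtholate, addition to a phenolate aldehyde and one-flask sulfinate trapping may each be sluggish. The fallback sets out from 2 and 3 and comes back at 7. MOMCl and i-Pr2NEt convert 2 into 4-bromo-5-methoxy-1-(methoxymethoxy)naphthalene F5 and 3 into 5-methoxy-2-(methoxymethoxy)benzaldehyde F6. Exchange on F5 with n-BuLi (THF, −78 °C) and addition to F6 give [5-methoxy-2-(methoxymethoxy)phenyl][8-methoxy-4-(methoxymethoxy)naphthalen-1-yl]methanol F7. TolSO2Na and HCl in MeOH–THF at 40 °C remove both MOM groups and install the sulfone, rejoining the route at 7.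

**Further compounds**
F1 | step 3 | ethyl (4R)-4-(2-hydroxy-5-methoxyphenyl)-4-(4-hydroxy-8-methoxynaphthalen-1-yl)butanoate | COc1cccc2c(O)ccc([C@@H](CCC(=O)OCC)c3cc(OC)ccc3O)c12
F2 | step 4 | methyl (4R)-4-[2-(benzyloxy)-5-methoxyphenyl]-4-[4-(benzyloxy)-8-methoxynaphthalen-1-yl]butanoate | COc1cccc2c(OCc3ccccc3)ccc([C@@H](CCC(=O)OC)c3cc(OC)ccc3OCc3ccccc3)c12
F3 | step 4 | (4R)-4-[2-(benzyloxy)-5-methoxyphenyl]-4-[4-(benzyloxy)-8-methoxynaphthalen-1-yl]butanoic acid | COc1cccc2c(OCc3ccccc3)ccc([C@@H](CCC(=O)O)c3cc(OC)ccc3OCc3ccccc3)c12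
F4 | step 4 | (4R)-5-(benzyloxy)-4-[4-(benzyloxy)-8-methoxynaphthalen-1-yl]-8-methoxy-3,4-dihydronaphthalen-1(2H)-one | COc1cccc2c(OCc3ccccc3)ccc([C@H]3CCC(=O)c4c(OC)ccc(OCc5ccccc5)c43)c12
F5 | step 2 | 4-bromo-5-methoxy-1-(methoxymethoxy)naphthalene | COCOc1ccc(Br)c2c(OC)cccc12
F6 | step 2 | 5-methoxy-2-(methoxymethoxy)benzaldehyde | COCOc1ccc(OC)cc1C=O
F7 | step 2 | [5-methoxy-2-(methoxymethoxy)phenyl][8-methoxy-4-(methoxymethoxy)naphthalen-1-yl]methanol (racemic) | COCOc1ccc(OC)cc1C(O)c1ccc(OCOC)c2cccc(OC)c12
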